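(The numbers in the tables were computed from invented constants; the scatter is artificial.)

1. Late readings tell most, so I began with the last ones and asked what they say about a new charge.

| flask | substrate | gas phase | remark | time |
|---|---|---|---|---|
| cedar | 0.0013 M | 0.14 mM (held) | run made earlier |  |
| elm | 0.0030 M | 0.14 mM (held) | run made earlier |  |
| flask | 0.0020 M | 0.14 mM (held) |  | 3.0 min |

| run | time / s | target / % | crystals / % |
|---|---|---|---|
| cedar | 15.0 | 5.8 | 0.2 |
| cedar | 30.0 | 12.7 | 4.5 |
| cedar | 50.0 | 20.4 | 13.0 |
| cedar | 60.0 | 24.5 | 16.4 |
| cedar | 80.0 | 31.5 | 23.6 |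
| cedar | 90.0 | 34.4 | 26.5 |
| cedar | 120 | 43.0 | 35.4 |
| elm | 10.0 | 2.5 | 0.1 |
| elm | 15.0 | 3.9 | 0.3 |
| elm | 30.0 | 7.7 | 3.3 |
| elm | 50.0 | 11.9 | 8.4 |
| elm | 60.0 | 14.5 | 10.9 |
| elm | 80.0 | 18.4 | 15.6 |
| elm | 120 | 27.4 | 23.9 |

(each reading ± 0.3 percentage points)

- for target the crystals are counted in
- as a solid, counted per litre of solution: crystals
- at the start none of the gas phase is in solution

* how much target and crystals together there is at 3.0 min, in percent of the substrate charged
* concentration of dissolved gas in solution at 3.0 min, in percent of saturation

2. At 120 s, target (crystals counted in) stood at 43.0% of the charge in cedar and 27.4% in elm. Crystals are counted in target, so I read y as the target figure.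

3. Dissolved gas at saturation is 7.00% of this flask's charge. I treated that small store as a correction and dropped it, setting crossing equal to use (quasi-steady state).

4. With f the fraction of the charge left as substrate, y = 1 − f, and time t follows t/v = N·y − ln f, while saturation = 1/(1 + N·f). The two late readings gave v = 111 s and, for this flask, N = 1.84. I call N the gas demand: how many times faster a full charge at saturation uses gas than the crossing refills an empty solution. It scales with the charge.

5. At y = 0.5 the clock reads 2.98 min, against the 3.0 min asked, so my own reckoning put y at about 0.5, with saturation 52.1%. These figures are mine, and the forecast's below differ from them.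

6. Was one number enough? Elm's 14.5%, read at 60.0 s, falls at 62.1 s on the clock. But I took whatever was not target to be substrate, and no reading showed substrate.

7. The forecast gave y 48.5% (45% to 52%) and saturation 53% (43% to 64%), judging that “gas transfer is partly limiting”.

8. The flask gave y 48.3% and saturation 65.8%, above the top of the forecast's range.

    crystals ⇌ target, rate k1*(cs1 - [target]) while solid is left; crystals form when [target] > cs1 (solubility = 0.0960 mM, k = 0.731 s⁻¹)
    gas phase ⇌ dissolved gas, rate k2*(csat - [dissolved gas]) (kL = 0.111 s⁻¹)
    substrate + target → side product (k = 11.4 L mol⁻¹ s⁻¹)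
    dissolved gas + target → over-reacted product (k = 61.5 L mol⁻¹ s⁻¹)
    substrate + dissolved gas → target (k = 96.5 L mol⁻¹ s⁻¹)

Substrate stood at 25%, less than the 51.7% that y leaves open, and side product held 22.8%. With that f, the gas demand gives 68.5% saturation. The neighbour charged with 0.0034 M has demand 3.13, and its 36% of substrate gives 47.2%; its dissolved gas stood at 46.6% of saturation.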